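(The runs were generated by integration with constants of no real substance; the scatter is artificial.)

We decide to follow the flask up to 5.0% conversion and to freeze whatever barely moves in that stretch: the partner, both substrates and the precatalyst.

in all of them: left-handed substrate 0.25 M; right-handed substrate 0.25 M
- amber: partner 0.52 M; precatalyst 5 mM; run made earlier
- ochre: partner 0.83 M; precatalyst 5 mM; run made earlier
- flask: partner 0.375 M; precatalyst 5.0 mM

| run | time / min | left-handed product / % |
|---|---|---|
| amber | 1.33 | 19.8 |
| amber | 2.50 | 36.0 |
| amber | 4.00 | 42.7 |
| amber | 5.00 | 45.0 |
| amber | 6.00 | 46.8 |
| amber | 8.00 | 47.9 |
| ochre | 0.667 | 16.1 |
| ochre | 1.00 | 27.4 |
| ochre | 2.00 | 44.4 |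
| ochre | 3.00 | 48.6 |
| ochre | 5.00 | 49.8 |
| ochre | 8.00 | 50.4 |

(standard deviation of a reading: 0.5 percentage points)

* factor on the rate of making left-handed product when 5.0% of the left-handed substrate and right-handed substrate together are converted if partner is charged twice over
* factor on the rate when 5.0% of the left-handed substrate and right-handed substrate together are converted if precatalyst is charged at 0.50 mM instead

- catalyst is single-handed; left-handed substrate and right-handed substrate are mirror images of each other, charged as a racemate, each of them at the stated concentration
- what may be going on: partner + catalyst + left-handed substrate -> catalyst + left-handed product; partner + catalyst + right-handed substrate -> catalyst + right-handed product; partner + precatalyst -> catalyst + spent reagent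
- no earlier run changes the charge of precatalyst; that part of a forecast is a guess

We assume that partner turns precatalyst into catalyst and that the rate is first order in catalyst; no earlier run tests the second part, because none changes the precatalyst charge. With those amounts frozen, the catalyst rises in step with time, so the rate does too, and the converted amount grows as partner squared, times precatalyst, times time squared. A fixed conversion is therefore reached sooner as partner times the square root of precatalyst grows, and the rate there scales with that same product. This gives two answers. In this reckoning doubling partner doubles the rate, and the 0.50 mM charge multiplies it by the ramp factor, the square root of the ratio of the precatalyst charges, 0.316.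

The readings offer a second way to the partner factor. The amber run reads 19.8% of left-handed product at 1.33 min, and the ochre run, interpolated, reaches that level at 0.776 min. That is a time ratio of 1.71 against a partner ratio of 1.60, so doubling gives about 2.22 as read, with the scatter of the readings and at a level above the 5.0% asked about, which is close to our two.

Is the catalyst still rising? A fixed amount of catalyst, with substrates and partner falling, gives product no faster than in step with time, yet between its first two readings the ochre run's left-handed product grows by a factor of 1.70 while time grows by a factor of 1.50, so these readings show the catalyst in the ochre run still rising.

The forecast gives 2.15 and 0.2, reasoning that “With one-tenth the precatalyst, and assuming first order in catalyst, the point comes late”. Its second figure is lower than our ramp factor.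

The simulation gives 2.07 and 0.301, the second close to the ramp factor 0.316. At that conversion with the 0.50 mM charge, 79.6% of the catalyst charge is still precatalyst and 20.4% is catalyst, so the precatalyst we froze has moved there.

    partner + catalyst + left-handed substrate → catalyst + left-handed product (k = 1850 L² mol⁻² min⁻¹)
    partner + catalyst + right-handed substrate → catalyst + right-handed product (k = 1000 L² mol⁻² min⁻¹)
    partner + precatalyst → catalyst + spent reagent (k = 0.336 L mol⁻¹ min⁻¹)

In the flask, partner is the limiting reagent, charged at 0.375 M against 0.500 M of substrates together, and at 10.0 min the left-handed path uses it more slowly than the right-handed one, by a ratio of 0.83, with a half-life of 4.5 min by the right-handed path. At that time the flask holds 3.7% of its partner, 17% of its left-handed substrate and 39% of its right-handed substrate.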